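## Retrosynthetic overview
1. Target 17 is mesquitol-(4α→6)-mesquitol (upper unit 2R,3S,4R; lower unit 2R,3S). 17 ⇐ hydrogenolysis of octabenzyl ether 16 ⇐ hydroboration–oxidation of 4-aryl-flav-3-ene 14, which sets upper C3 and C4 from C2.
2. Interflavan C4–C6 bond of 14 ⇐ flavanone tosylhydrazone 7 + aryl bromide 12. The C4 carbonyl carbon is used as a donor (diazo/palladium-carbene form), so two acceptor carbons (C=O and C–Br) are joined.
3. 12 ⇐ C6 bromination of tetra-O-benzylmesquitol 11 ⇐ hydroboration of flav-3-ene 9 ⇐ Shapiro reaction of the same hydrazone 7. 7 ⇐ (2S)-flavanone 6 ⇐ enantioselective conjugate arylation of chromone 4 (from gallacetophenone 1) with boronic acid 5.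
4. Ring order: ring A is bought; the pyranone ring is closed in step 2; ring B is attached in step 3; the two units are joined last; no ring is formed after the coupling.

Assumption: 1 and 5 are bought, and the R enantiomer of t-BuPyOx is taken to give the 2S flavanone; if the first batch shows the opposite sense (chiral HPLC, optical rotation), the S ligand is used instead.

## Route

Step 1
Reactants: 1 gallacetophenone (1-(2,3,4-trihydroxyphenyl)ethan-1-one)
Product: 2 1-[3,4-bis(benzyloxy)-2-hydroxyphenyl]ethan-1-one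
Conditions: BnBr (2.1 equiv), K2CO3 (2.2 equiv), DMF, rt
Reagents that add atoms: benzyl bromide BrCc1ccccc1
Why: Williamson etherification; the 2-OH is hydrogen-bonded to the acetyl carbonyl and is the least nucleophilic, so only the 3- and 4-OH groups are benzylated.

Step 2
Reactants: 2 1-[3,4-bis(benzyloxy)-2-hydroxyphenyl]ethan-1-one
Product: 4 7,8-bis(benzyloxy)-4H-chromen-4-one, via enaminone 3 (not isolated)
Conditions: Me2NCH(OMe)2, toluene, 100 °C; then aq. HCl (2 equiv), CH2Cl2, 40 °C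
Reagents that add atoms: N,N-dimethylformamide dimethyl acetal COC(OC)N(C)C
Why: Enaminone formation followed by acid-induced intramolecular conjugate addition–elimination of dimethylamine closes the pyranone ring (standard chromone synthesis); no stereocentre is formed.

Step 3
Reactants: 4 7,8-bis(benzyloxy)-4H-chromen-4-one; 5 [3,4-bis(benzyloxy)phenyl]boronic acid (2 equiv)
Product: 6 (2S)-7,8-bis(benzyloxy)-2-[3,4-bis(benzyloxy)phenyl]-2,3-dihydro-4H-chromen-4-one
Conditions: Pd(OCOCF3)2 (5 mol%), (R)-t-BuPyOx (6 mol%), NH4PF6 (30 mol%), H2O (5 equiv), ClCH2CH2Cl, 60 °C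
Reagents that add atoms: none
Why: Enantioselective palladium-catalysed conjugate addition of an arylboronic acid to a chromone (Hayashi–Miyaura-type 1,4-addition); the pyridine-oxazoline ligand controls the face of aryl transfer to C2 and sets the 2S centre, the only stereocentre of the route that is not relayed from another one.

Step 4
Reactants: 6 (2S)-7,8-bis(benzyloxy)-2-[3,4-bis(benzyloxy)phenyl]-2,3-dihydro-4H-chromen-4-one
Product: 7 N'-[(2S)-7,8-bis(benzyloxy)-2-[3,4-bis(benzyloxy)phenyl]-2,3-dihydro-4H-chromen-4-ylidene]-4-methylbenzenesulfonohydrazide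
Conditions: TsNHNH2 (1.1 equiv), MeOH/THF, 40 °C
Reagents that add atoms: 4-methylbenzenesulfonohydrazide Cc1ccc(cc1)S(=O)(=O)NN
Why: Hydrazone condensation under near-neutral conditions; no base is present that could open the pyranone ring through C3, so the 2S centre is kept.

Step 5
Reactants: 7 tosylhydrazone of 6 (about 60% of the batch)
Product: 9 (2S)-7,8-bis(benzyloxy)-2-[3,4-bis(benzyloxy)phenyl]-2H-chromene, via vinyllithium 8 (not isolated)
Conditions: LiN(iPr)2 (3.0 equiv), THF, −78 °C to rt; then H2O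
Reagents that add atoms: none
Why: Shapiro reaction: LiN(iPr)2 removes the N–H and then a C3–H (the only α-hydrogens), the dianion loses sulfinate and N2 on warming to give vinyllithium 8 without any diazo or carbene stage, and protonation of 8 at C4 (by diisopropylamine or on the quench) leaves the C3=C4 alkene with C2 untouched.

Step 6
Reactants: 9 (2S)-7,8-bis(benzyloxy)-2-[3,4-bis(benzyloxy)phenyl]-2H-chromene
Product: 11 (2R,3S)-7,8-bis(benzyloxy)-2-[3,4-bis(benzyloxy)phenyl]-3,4-dihydro-2H-chromen-3-ol (tetra-O-benzylmesquitol), via alkylborane 10 (not isolated)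
Conditions: BH3·THF (2 equiv), THF, 0 °C to rt; then aq. NaOH, H2O2, 0 °C
Reagents that add atoms: hydrogen peroxide OO
Why: Hydroboration–oxidation of the styrene-type double bond: boron adds to C3 (the carbon remote from ring A) from the face opposite the C2 aryl group, and oxidation with retention gives the 2,3-trans alcohol (3S; the C2 descriptor changes from S to R by CIP ranking only).

Step 7
Reactants: 11 (2R,3S)-tetra-O-benzylmesquitol
Product: 12 (2R,3S)-7,8-bis(benzyloxy)-2-[3,4-bis(benzyloxy)phenyl]-6-bromo-3,4-dihydro-2H-chromen-3-ol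
Conditions: NBS (1.0 equiv), CH2Cl2, −40 to 0 °C, dark
Reagents that add atoms: N-bromosuccinimide O=C1CCC(=O)N1Br
Why: Electrophilic aromatic bromination; C6 is para to the coplanar ring oxygen and ortho to the 7-benzyloxy group, so it is the most activated position (each free position of ring B is activated by only one ortho or para ether oxygen).

Step 8
Reactants: 7 tosylhydrazone of 6 (1.3 equiv); 12 6-bromo-tetra-O-benzylmesquitol
Product: 14 (2R,3S)-7,8-bis(benzyloxy)-6-{(2S)-7,8-bis(benzyloxy)-2-[3,4-bis(benzyloxy)phenyl]-2H-chromen-4-yl}-2-[3,4-bis(benzyloxy)phenyl]-3,4-dihydro-2H-chromen-3-ol, via diazo compound 13 (not isolated)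
Conditions: Pd2(dba)3 (2.5 mol%), XPhos (10 mol%), LiOtBu (3.5 equiv), 1,4-dioxane, 90 °C, dark
Reagents that add atoms: none
Why: Barluenga cross-coupling: base converts 7 into diazo compound 13, whose carbon (the former carbonyl carbon, now a donor) is captured by the arylpalladium bromide from 12 as a palladium carbene; aryl migration and β-hydride elimination from C3 then give the C3=C4 alkene, so two carbons that are both acceptors in their own right (C=O and C–Br) are joined while C2 and the lower-unit stereocentres are untouched.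

Step 9
Reactants: 14 4-aryl-flav-3-ene
Product: 16 (2R,3S,4S)-7,8-bis(benzyloxy)-2-[3,4-bis(benzyloxy)phenyl]-4-{(2R,3S)-7,8-bis(benzyloxy)-2-[3,4-bis(benzyloxy)phenyl]-3-hydroxy-3,4-dihydro-2H-chromen-6-yl}-3,4-dihydro-2H-chromen-3-ol, via bis-borane 15 (not isolated)
Conditions: BH3·THF (6 equiv), THF, 0 to 40 °C; then aq. NaOH, H2O2, 0 °C to rt
Reagents that add atoms: hydrogen peroxide OO
Why: Hydroboration–oxidation: BH3 adds syn across C3=C4 from the face opposite the C2 aryl group with boron on the less substituted C3, so H at C4 and OH at C3 (oxidation with retention) end up on the same face, which makes the 3-OH trans to both aryl groups (2,3-trans-3,4-trans; C4 is S in 16 and R in 17 only because debenzylation changes the CIP ranking of the two aryl groups).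

Step 10
Reactants: 16 octa-O-benzyl dimer
Product: 17 (2R,3S,4R)-2-(3,4-dihydroxyphenyl)-4-[(2R,3S)-2-(3,4-dihydroxyphenyl)-3,7,8-trihydroxy-3,4-dihydro-2H-chromen-6-yl]-3,4-dihydro-2H-chromene-3,7,8-triol
Conditions: H2 (1 atm), Pd(OH)2 on carbon, THF/MeOH, rt
Reagents that add atoms: none
Why: Hydrogenolysis of eight benzyl aryl ethers under neutral conditions; the acid-labile interflavan bond and all five stereocentres are untouched.

## Compound list
1 | gallacetophenone | CC(=O)c1ccc(O)c(O)c1O | starting material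
2 | 1-[3,4-bis(benzyloxy)-2-hydroxyphenyl]ethan-1-one | CC(=O)c1ccc(OCc2ccccc2)c(OCc2ccccc2)c1O | intermediate
3 | (E)-1-[3,4-bis(benzyloxy)-2-hydroxyphenyl]-3-(dimethylamino)prop-2-en-1-one (not isolated) | CN(C)/C=C/C(=O)c1ccc(OCc2ccccc2)c(OCc2ccccc2)c1O | intermediate
4 | 7,8-bis(benzyloxy)-4H-chromen-4-one | O=c1ccoc2c(OCc3ccccc3)c(OCc3ccccc3)ccc12 | intermediate
5 | [3,4-bis(benzyloxy)phenyl]boronic acid | OB(O)c1ccc(OCc2ccccc2)c(OCc2ccccc2)c1 | starting material
6 | (2S)-7,8-bis(benzyloxy)-2-[3,4-bis(benzyloxy)phenyl]-2,3-dihydro-4H-chromen-4-one | O=C1C[C@@H](c2ccc(OCc3ccccc3)c(OCc3ccccc3)c2)Oc2c(OCc3ccccc3)c(OCc3ccccc3)ccc12 | intermediate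
7 | N-tosylhydrazone of 6 (2S; C=N geometry not defined, lost in steps 5 and 8) | Cc1ccc(cc1)S(=O)(=O)NN=C1C[C@@H](c2ccc(OCc3ccccc3)c(OCc3ccccc3)c2)Oc2c(OCc3ccccc3)c(OCc3ccccc3)ccc12 | intermediate
8 | [(2S)-7,8-bis(benzyloxy)-2-[3,4-bis(benzyloxy)phenyl]-2H-chromen-4-yl]lithium (not isolated) | [Li]C1=C[C@@H](c2ccc(OCc3ccccc3)c(OCc3ccccc3)c2)Oc2c(OCc3ccccc3)c(OCc3ccccc3)ccc12 | intermediate
9 | (2S)-7,8-bis(benzyloxy)-2-[3,4-bis(benzyloxy)phenyl]-2H-chromene | C1=C[C@@H](c2ccc(OCc3ccccc3)c(OCc3ccccc3)c2)Oc2c(OCc3ccccc3)c(OCc3ccccc3)ccc12 | intermediate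
10 | [(2S,3S)-7,8-bis(benzyloxy)-2-[3,4-bis(benzyloxy)phenyl]-3,4-dihydro-2H-chromen-3-yl]borane (2,3-trans; drawn as the monoalkylborane; not isolated) | c1cc2c(c(OCc3ccccc3)c1OCc1ccccc1)O[C@H](c1ccc(OCc3ccccc3)c(OCc3ccccc3)c1)[C@@H](B)C2 | intermediate
11 | (2R,3S)-7,8-bis(benzyloxy)-2-[3,4-bis(benzyloxy)phenyl]-3,4-dihydro-2H-chromen-3-ol | c1cc2c(c(OCc3ccccc3)c1OCc1ccccc1)O[C@H](c1ccc(OCc3ccccc3)c(OCc3ccccc3)c1)[C@@H](O)C2 | intermediate
12 | (2R,3S)-7,8-bis(benzyloxy)-2-[3,4-bis(benzyloxy)phenyl]-6-bromo-3,4-dihydro-2H-chromen-3-ol | Brc1cc2c(c(OCc3ccccc3)c1OCc1ccccc1)O[C@H](c1ccc(OCc3ccccc3)c(OCc3ccccc3)c1)[C@@H](O)C2 | intermediate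
13 | (2S)-7,8-bis(benzyloxy)-2-[3,4-bis(benzyloxy)phenyl]-4-diazo-3,4-dihydro-2H-chromene (not isolated) | [N-]=[N+]=C1C[C@@H](c2ccc(OCc3ccccc3)c(OCc3ccccc3)c2)Oc2c(OCc3ccccc3)c(OCc3ccccc3)ccc12 | intermediate
14 | (2R,3S)-7,8-bis(benzyloxy)-6-{(2S)-7,8-bis(benzyloxy)-2-[3,4-bis(benzyloxy)phenyl]-2H-chromen-4-yl}-2-[3,4-bis(benzyloxy)phenyl]-3,4-dihydro-2H-chromen-3-ol | C1(c3cc4c(c(OCc5ccccc5)c3OCc3ccccc3)O[C@H](c3ccc(OCc5ccccc5)c(OCc5ccccc5)c3)[C@@H](O)C4)=C[C@@H](c3ccc(OCc4ccccc4)c(OCc4ccccc4)c3)Oc2c(OCc3ccccc3)c(OCc3ccccc3)ccc12 | intermediate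
15 | bis-borane: 16 with BH2 in place of the upper 3-OH (same spatial arrangement) and the lower 3-OH as its O-BH2 ester (not isolated) | O(Cc1ccccc1)c1ccc([C@H]2Oc3c(ccc(OCc4ccccc4)c3OCc3ccccc3)[C@@H](c3cc4c(c(OCc5ccccc5)c3OCc3ccccc3)O[C@H](c3ccc(OCc5ccccc5)c(OCc5ccccc5)c3)[C@@H](OB)C4)[C@@H]2B)cc1OCc1ccccc1 | intermediate
16 | (2R,3S,4S)-7,8-bis(benzyloxy)-2-[3,4-bis(benzyloxy)phenyl]-4-{(2R,3S)-7,8-bis(benzyloxy)-2-[3,4-bis(benzyloxy)phenyl]-3-hydroxy-3,4-dihydro-2H-chromen-6-yl}-3,4-dihydro-2H-chromen-3-ol (2,3-trans-3,4-trans, same spatial arrangement as 17) | O(Cc1ccccc1)c1ccc([C@H]2Oc3c(ccc(OCc4ccccc4)c3OCc3ccccc3)[C@@H](c3cc4c(c(OCc5ccccc5)c3OCc3ccccc3)O[C@H](c3ccc(OCc5ccccc5)c(OCc5ccccc5)c3)[C@@H](O)C4)[C@@H]2O)cc1OCc1ccccc1 | intermediate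
17 | (2R,3S,4R)-2-(3,4-dihydroxyphenyl)-4-[(2R,3S)-2-(3,4-dihydroxyphenyl)-3,7,8-trihydroxy-3,4-dihydro-2H-chromen-6-yl]-3,4-dihydro-2H-chromene-3,7,8-triol | Oc1ccc([C@H]2Oc3c(ccc(O)c3O)[C@@H](c3cc4c(c(O)c3O)O[C@H](c3ccc(O)c(O)c3)[C@@H](O)C4)[C@@H]2O)cc1O | target

## Step count and risks
Total step count: 10. Longest linear sequence: 10 (steps 1 to 10 in a row; hydrazone 7 enters twice, in steps 5 and 8).

The three steps most likely to fail:

Step 8. The bromide is electron-rich, ortho-alkoxy-substituted and carries a free secondary hydroxyl. At 90 °C the 2H-chromene may lose some C2 integrity through reversible ring opening. Part of 13 may also collapse to 9 by a carbene 1,2-hydrogen shift, which is harmless because 9 is recycled into step 6. The fallback sets out from 6 (12 is used as made) and comes back at 14. Flavanone 6 is treated with Tf2O and 2,6-di-tert-butyl-4-methylpyridine (CH2Cl2, 0 °C) to give the vinyl triflate F1; no strong base is present, so the pyran ring stays closed. Miyaura borylation (bis(pinacolato)diboron, PdCl2(dppf), KOAc, 1,4-dioxane, 80 °C) gives the vinyl boronate F2. F2 is joined to 12 by Suzuki–Miyaura coupling (PdCl2(dppf), K3PO4, dioxane/water, 60 °C) to reach 14 without diazo chemistry.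

Step 3. The 7,8-dialkoxychromone is a weak acceptor, so conversion and enantiomeric excess may fall short. A shortfall in enantiomeric excess is partly tolerable, because the minor enantiomer ends up mostly in diastereomers of 14 and 16 that are removed by chromatography. The fallback sets out from 2 and comes back at 6. Claisen–Schmidt condensation of 2 with 3,4-bis(benzyloxy)benzaldehyde F3 (KOH, EtOH) gives the 2'-hydroxychalcone F4. NaOAc in refluxing EtOH closes it to the racemic flavanone F5. Preparative chromatography on a cellulose tris(3,5-dimethylphenylcarbamate) phase delivers the 2S enantiomer, which is 6. The 2R enantiomer is racemised with base (ring opening and re-closure through F4) and recycled.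

Step 5. In the dianion the C3 carbanion sits β to the ring oxygen, so it may expel the phenoxide and open the ring to a chalcone-type hydrazone before it fragments to 8. This costs yield but cannot racemise C2, because the opened material does not re-close to 9. The fallback sets out from 6 and comes back at 9. NaBH4 (MeOH/THF, 0 °C) gives the 2,4-cis flavan-4-ol F6. F6 loses water with catalytic pyridinium p-toluenesulfonate in toluene over molecular sieves at 60 °C (the 7-benzyloxy group stabilises the benzylic cation) to give 9.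

## Further compounds
F1 | step 8 | (2S)-7,8-bis(benzyloxy)-2-[3,4-bis(benzyloxy)phenyl]-2H-chromen-4-yl trifluoromethanesulfonate | O=S(=O)(OC1=C[C@@H](c2ccc(OCc3ccccc3)c(OCc3ccccc3)c2)Oc2c(OCc3ccccc3)c(OCc3ccccc3)ccc12)C(F)(F)F
F2 | step 8 | (2S)-7,8-bis(benzyloxy)-2-[3,4-bis(benzyloxy)phenyl]-4-(4,4,5,5-tetramethyl-1,3,2-dioxaborolan-2-yl)-2H-chromene | CC1(C)OB(OC1(C)C)C1=C[C@@H](c2ccc(OCc3ccccc3)c(OCc3ccccc3)c2)Oc2c(OCc3ccccc3)c(OCc3ccccc3)ccc12
F3 | step 3 | 3,4-bis(benzyloxy)benzaldehyde (bought) | O=Cc1ccc(OCc2ccccc2)c(OCc2ccccc2)c1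
F4 | step 3 | (E)-1-[3,4-bis(benzyloxy)-2-hydroxyphenyl]-3-[3,4-bis(benzyloxy)phenyl]prop-2-en-1-one | O=C(/C=C/c1ccc(OCc2ccccc2)c(OCc2ccccc2)c1)c1ccc(OCc2ccccc2)c(OCc2ccccc2)c1O
F5 | step 3 | racemic 7,8-bis(benzyloxy)-2-[3,4-bis(benzyloxy)phenyl]-2,3-dihydro-4H-chromen-4-one | O=C1CC(c2ccc(OCc3ccccc3)c(OCc3ccccc3)c2)Oc2c(OCc3ccccc3)c(OCc3ccccc3)ccc12
F6 | step 5 | (2S,4S)-7,8-bis(benzyloxy)-2-[3,4-bis(benzyloxy)phenyl]-3,4-dihydro-2H-chromen-4-ol (2,4-cis) | O[C@H]1C[C@@H](c2ccc(OCc3ccccc3)c(OCc3ccccc3)c2)Oc2c(OCc3ccccc3)c(OCc3ccccc3)ccc12
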